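**Retrosynthetic overview**

1. Germacranolide numbering is used: C1 ketone, C2 =CH, C3 enol-ether carbon, C4(=C15H2), C5 carbinol, C6 lactone O-carbon, C7, C8 ester carbon (its oxygen is O8), C9, C10(C14H3), C11(=C13H2), C12. The last cut is O–C3 of the furanone: transannular 5-endo-dig addition of the C10 hydroxyl to a C1 ynone.
2. The key cut is C1–C2. The ten-membered carbocycle closes when a C2 alkynyllithium attacks C1, which is the carbonyl of a γ-lactone C1(=O)–O8–C8 that is not in the target. The bridged hemiketal fragments at C1–O8 to the cyclodecynone and releases O8 as the alkoxide, which is isobutyrylated in the same flask.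
3. That temporary lactone is the γ-lactone of D-glutamic acid. Its five carbons become C7, C8, C9, C10 and C1; it supplies C8, directs the hydroxylation that creates quaternary C10, and masks O8 and C1.
4. The α-methylene lactone (C6–C7 bond, C11–C13) comes from an indium Barbier union of an allylic bromide with an aldehyde that holds C2–C6 and C15 (C5 from (R)-glycerate). Ring order: glutamate lactone (from the start), cis α-methylene lactone (step 15), ten-membered ring (step 17), furanone (step 18).
5. Enabling feature: C1 and O8 are 1,4-related across C9–C10, so they can be tied as a five-membered lactone. The cis-fused C6–C7 lactone holds C5 and C8 gauche, which lays C2 over C1, and quaternary C10 leaves C1 without an α-hydrogen.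

Key step: step 17

Remark: the SMILES is read as 5S,6R,7R,8R,10S with H6 and H7 cis (cis-fused lactone), and the route is built for that isomer. The four starting materials of steps 1, 7 and 9 are taken as commercial.

**Route**

Step 1
Reactants: 1 (R)-5-(hydroxymethyl)dihydrofuran-2(3H)-one
Product: 2 (R)-5-((benzyloxy)methyl)dihydrofuran-2(3H)-one
Conditions: BnOC(=NH)CCl3, TfOH (cat.), CH2Cl2/cyclohexane, 0 °C to rt
Reagents that add atoms: benzyl 2,2,2-trichloroacetimidate, ClC(Cl)(Cl)C(=N)OCc1ccccc1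
Why: Acid-catalysed O-benzylation with the trichloroacetimidate needs no base, so the lactone is neither opened nor epimerised and the stereocentre (future C8) is untouched.

Step 2
Reactants: 2 (R)-5-((benzyloxy)methyl)dihydrofuran-2(3H)-one
Product: 4 (3S,5R)-5-((benzyloxy)methyl)-3-methyldihydrofuran-2(3H)-one, via lithium enolate 3 (not isolated)
Conditions: LiN(iPr)2 (LDA), THF, −78 °C; MeI, −78 to −40 °C
Reagents that add atoms: iodomethane, CI
Why: Lactone enolate alkylation should place the methyl group mainly anti to the benzyloxymethyl group; this centre is re-enolised in step 3, so any cis epimer can be carried along.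

Step 3
Reactants: 4 (3S,5R)-5-((benzyloxy)methyl)-3-methyldihydrofuran-2(3H)-one
Product: 6 (3S,5R)-5-((benzyloxy)methyl)-3-hydroxy-3-methyldihydrofuran-2(3H)-one, via potassium enolate 5 (not isolated)
Conditions: KN(SiMe3)2, THF, −78 °C; 2-(phenylsulfonyl)-3-phenyloxaziridine; aq. NH4Cl
Reagents that add atoms: 2-(phenylsulfonyl)-3-phenyloxaziridine, O=S(=O)(c1ccccc1)N1OC1c1ccccc1
Why: Enolate hydroxylation with an N-sulfonyloxaziridine should occur on the ring face opposite the benzyloxymethyl group, which puts the hydroxyl trans to it and sets the quaternary centre (C10 of the target) as S.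

Step 4
Reactants: 6 (3S,5R)-5-((benzyloxy)methyl)-3-hydroxy-3-methyldihydrofuran-2(3H)-one
Product: 7 (3S,5R)-5-((benzyloxy)methyl)-3-methyl-3-((triethylsilyl)oxy)dihydrofuran-2(3H)-one
Conditions: TESOTf, 2,6-lutidine, CH2Cl2, −78 to 0 °C
Reagents that add atoms: triethylsilyl trifluoromethanesulfonate, CC[Si](CC)(CC)OS(=O)(=O)C(F)(F)F
Why: Silyl triflate silylation is the standard way to protect a hindered tertiary alcohol; no stereocentre is involved.

Step 5
Reactants: 7 (3S,5R)-5-((benzyloxy)methyl)-3-methyl-3-((triethylsilyl)oxy)dihydrofuran-2(3H)-one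
Product: 8 (3S,5R)-5-(hydroxymethyl)-3-methyl-3-((triethylsilyl)oxy)dihydrofuran-2(3H)-one
Conditions: H2 (1 atm), Pd/C, EtOAc, rt
Reagents that add atoms: none
Why: Hydrogenolysis of the benzyl ether in a non-protic solvent should leave the lactone and the tertiary TES ether intact.

Step 6
Reactants: 8 (3S,5R)-5-(hydroxymethyl)-3-methyl-3-((triethylsilyl)oxy)dihydrofuran-2(3H)-one
Product: 9 (2R,4S)-4-methyl-5-oxo-4-((triethylsilyl)oxy)tetrahydrofuran-2-carbaldehyde
Conditions: DMP, NaHCO3, CH2Cl2, 0 °C to rt; used crude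
Reagents that add atoms: none
Why: Buffered Dess–Martin oxidation is base-free, so the α-oxygenated aldehyde should form without epimerisation at the carbon that becomes C8.

Step 7
Reactants: 9 (2R,4S)-4-methyl-5-oxo-4-((triethylsilyl)oxy)tetrahydrofuran-2-carbaldehyde; 10 methyl acrylate
Product: 11 methyl 2-{hydroxy[(2R,4S)-4-methyl-5-oxo-4-((triethylsilyl)oxy)tetrahydrofuran-2-yl]methyl}acrylate (both carbinol epimers)
Conditions: DABCO, methyl acrylate (excess, neat), rt
Reagents that add atoms: none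
Why: In this Morita–Baylis–Hillman reaction the electron-poor α-oxygenated aldehyde is a fast acceptor, and the new carbinol centre is erased in step 8, so its configuration does not matter.

Step 8
Reactants: 11 methyl 2-{hydroxy[(2R,4S)-4-methyl-5-oxo-4-((triethylsilyl)oxy)tetrahydrofuran-2-yl]methyl}acrylate
Product: 12 methyl (Z)-2-(bromomethyl)-3-[(2R,4S)-4-methyl-5-oxo-4-((triethylsilyl)oxy)tetrahydrofuran-2-yl]acrylate
Conditions: NBS, Me2S, CH2Cl2, −20 to 0 °C
Reagents that add atoms: N-bromosuccinimide, BrN1C(=O)CCC1=O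
Why: Bromination with allylic transposition (SN2′ attack of bromide on the alkoxysulfonium salt) should give the thermodynamically preferred trisubstituted (Z)-2-(bromomethyl)enoate.

Step 9
Reactants: 13 methyl (R)-2,2-dimethyl-1,3-dioxolane-4-carboxylate; 14 ethynyltrimethylsilane
Product: 16 (R)-1-(2,2-dimethyl-1,3-dioxolan-4-yl)-3-(trimethylsilyl)prop-2-yn-1-one, via lithium (trimethylsilyl)acetylide 15 (not isolated)
Conditions: n-BuLi, THF, −78 °C; BF3·OEt2; then the ester, −78 °C; aq. NH4Cl
Reagents that add atoms: none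
Why: BF3-promoted acylation of a lithium acetylide by an ester stops at the ynone because the tetrahedral adduct survives until the quench, and at −78 °C the α-stereocentre (future C5) should be retained.

Step 10
Reactants: 16 (R)-1-(2,2-dimethyl-1,3-dioxolan-4-yl)-3-(trimethylsilyl)prop-2-yn-1-one
Product: 17 (S)-2,2-dimethyl-4-[4-(trimethylsilyl)but-1-en-3-yn-2-yl]-1,3-dioxolane
Conditions: Ph3PCH3Br, KN(SiMe3)2, THF, 0 °C; then the ynone, −78 to 0 °C
Reagents that add atoms: methyltriphenylphosphonium bromide, C[P+](c1ccccc1)(c1ccccc1)c1ccccc1.[Br-]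
Why: Wittig methylenation of the ynone gives the 2-substituted enyne (C4=C15); the bulky TMS group should suppress conjugate addition and the low temperature should prevent enolisation of the dioxolane centre.

Step 11
Reactants: 17 (S)-2,2-dimethyl-4-[4-(trimethylsilyl)but-1-en-3-yn-2-yl]-1,3-dioxolane
Product: 18 (S)-3-methylidene-5-(trimethylsilyl)pent-4-yne-1,2-diol
Conditions: AcOH/H2O (4:1), 40 °C
Reagents that add atoms: none
Why: Acid hydrolysis of the isopropylidene acetal; the alkynylsilane is stable to aqueous acetic acid.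

Step 12
Reactants: 18 (S)-3-methylidene-5-(trimethylsilyl)pent-4-yne-1,2-diol
Product: 19 (S)-1,2-bis((tert-butyldimethylsilyl)oxy)-3-methylidene-5-(trimethylsilyl)pent-4-yne
Conditions: TBSCl, imidazole, DMF, rt
Reagents that add atoms: tert-butyldimethylsilyl chloride, CC(C)(C)[Si](C)(C)Cl
Why: Standard silylation of both hydroxyl groups; the secondary TBS ether is the non-chelating group needed for step 15.

Step 13
Reactants: 19 (S)-1,2-bis((tert-butyldimethylsilyl)oxy)-3-methylidene-5-(trimethylsilyl)pent-4-yne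
Product: 20 (S)-2-((tert-butyldimethylsilyl)oxy)-3-methylidene-5-(trimethylsilyl)pent-4-yn-1-ol
Conditions: HF·pyridine, pyridine, THF, 0 °C
Reagents that add atoms: none
Why: Selective desilylation: buffered HF·pyridine should cleave the unhindered primary TBS ether well before the secondary one.

Step 14
Reactants: 20 (S)-2-((tert-butyldimethylsilyl)oxy)-3-methylidene-5-(trimethylsilyl)pent-4-yn-1-ol
Product: 21 (S)-2-((tert-butyldimethylsilyl)oxy)-3-methylidene-5-(trimethylsilyl)pent-4-ynal
Conditions: DMP, NaHCO3, CH2Cl2, 0 °C; used at once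
Reagents that add atoms: none
Why: Buffered Dess–Martin oxidation gives the α-silyloxy aldehyde without base, which should avoid epimerisation at C5 and migration of the double bond into conjugation.

Step 15
Reactants: 12 methyl (Z)-2-(bromomethyl)-3-[(2R,4S)-4-methyl-5-oxo-4-((triethylsilyl)oxy)tetrahydrofuran-2-yl]acrylate; 21 (S)-2-((tert-butyldimethylsilyl)oxy)-3-methylidene-5-(trimethylsilyl)pent-4-ynal
Product: 23 (4R,5R)-5-[(1S)-1-((tert-butyldimethylsilyl)oxy)-2-methylidene-4-(trimethylsilyl)but-3-yn-1-yl]-3-methylidene-4-[(2R,4S)-4-methyl-5-oxo-4-((triethylsilyl)oxy)tetrahydrofuran-2-yl]dihydrofuran-2(3H)-one, via hydroxy ester 22 (not isolated)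
Conditions: indium powder, THF/H2O, rt; then PPTS (cat.), CH2Cl2, rt
Reagents that add atoms: none
Why: In this Barbier allylation and lactonisation the allylindium from the (Z)-bromide should add through a closed six-membered chair with the C8 substituent axial, which gives syn C6/C7 (cis lactone); the aldehyde face is set by the polar 1,2-induction of the C5 silyloxy group (attack anti to the C5–O bond, C5–O/C6–O anti), the allyl face by A(1,3) strain at C8 (H8 in the alkene plane, attack anti to C9), the two preferences point to the same 6R,7R isomer, and acid then closes the γ-lactone onto the only free hydroxyl.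

Step 16
Reactants: 23 (the bis-lactone of step 15)
Product: 24 (4R,5R)-5-[(1S)-1-((tert-butyldimethylsilyl)oxy)-4-iodo-2-methylidenebut-3-yn-1-yl]-3-methylidene-4-[(2R,4S)-4-methyl-5-oxo-4-((triethylsilyl)oxy)tetrahydrofuran-2-yl]dihydrofuran-2(3H)-one
Conditions: NIS, AgNO3 (cat.), DMF, rt, dark
Reagents that add atoms: N-iodosuccinimide, IN1C(=O)CCC1=O
Why: Silver-catalysed iododesilylation converts the alkynylsilane directly into the 1-iodoalkyne needed for halogen–metal exchange and should leave the silyl ethers and both lactones untouched.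

Step 17
Reactants: 24 (the iodoalkyne of step 16)
Product: 28 (5S,6R,7R,8R,10S)-5-((tert-butyldimethylsilyl)oxy)-8-(isobutyryloxy)-1-oxo-10-((triethylsilyl)oxy)germacra-4(15),11(13)-dien-2-yn-12,6-olide, via alkynyllithium 25 (not isolated), via bridged lithium hemiketal 26 (not isolated), via ring-opened lithium alkoxide 27 (not isolated)
Conditions: n-BuLi (1.05 equiv), THF/Et2O, −100 °C, 0.002 M; −78 to −40 °C; then (iPrCO)2O, −78 to 0 °C
Reagents that add atoms: isobutyric anhydride, CC(C)C(=O)OC(=O)C(C)C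
Why: Proposed new method: iodine–lithium exchange on the 1-iodoalkyne should be faster at −100 °C than addition of n-BuLi to either lactone, and the C2 alkynyllithium then adds to the lactone carbonyl C1; the closest known reactions are the Parham cyclisation (exchange-triggered intramolecular acylation) and the opening of γ-lactones to γ-hydroxy ynones by lithium acetylides, neither of which has been used to close a ten-membered ring. The attack is a 10-exo-trig closure of the carbocycle C1–C10 (9-exo-trig for the O8-containing ring of the bridged hemiketal), and because that hemiketal holds the alkyne in a nine-membered ring it should relieve the strain by cleaving C1–O8, so the bicycle fragments to the cyclodecynone alkoxide. No stereocentre is formed: C1 is tetrahedral only in the hemiketal (OLi exo, fixed by the cis bridge) and ends as the ketone. The step needs site selectivity among C1, C12 and C13, and the substrate secures it: the cis C6–C7 lactone and the (8R,10S) glutamate lactone place C2 over the C1 face that carries the small C14 methyl, whereas attack at C12 or C13 would force the alkyne into a seven- or eight-membered ring. The freed C8 alkoxide should be acylated by the anhydride at −78 °C faster than it can translactonise to C12, which would have to pass through a 2,6-dioxabicyclo[2.2.1]heptane ortho ester, and quaternary C10 means the ynone cannot enolise.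

Step 18
Reactants: 28 (the ynone of step 17)
Product: 30 (5S,6R,7R,8R,10S)-5-((tert-butyldimethylsilyl)oxy)-8-(isobutyryloxy)-1-oxo-3,10-epoxygermacra-2,4(15),11(13)-trien-12,6-olide, via tertiary alcohol 29 (not isolated)
Conditions: HF·pyridine, pyridine, THF, 0 °C; then AuCl3 (5 mol %), CH2Cl2, rt
Reagents that add atoms: none
Why: Buffered HF·pyridine should remove the TES ether before the hindered allylic TBS ether, and AuCl3 as π-acid then triggers 5-endo-dig addition of the C10 hydroxyl to C3 (the known furan-3(2H)-one synthesis from γ-hydroxy ynones), helped by release of cycloalkyne strain; keeping O5 silylated prevents it from competing for the activated alkyne.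

Step 19
Reactants: 30 (the TBS ether of step 18)
Product: 31 (5S,6R,7R,8R,10S)-5-hydroxy-8-(isobutyryloxy)-1-oxo-3,10-epoxygermacra-2,4(15),11(13)-trien-12,6-olide (CNP0384113.2)
Conditions: HF·pyridine, THF, rt
Reagents that add atoms: none
Why: Acidic fluoride desilylation removes the last TBS ether without base, so the furanone, the isobutyrate and the α-methylene lactone should survive.

**Compound list**

1 | (R)-5-(hydroxymethyl)dihydrofuran-2(3H)-one (γ-lactone from D-glutamic acid) | OC[C@H]1CCC(=O)O1 | starting material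
2 | (R)-5-((benzyloxy)methyl)dihydrofuran-2(3H)-one | c1ccccc1COC[C@H]1CCC(=O)O1 | intermediate
3 | lithium enolate of 2 | [Li]OC1=CC[C@H](COCc2ccccc2)O1 | intermediate (not isolated)
4 | (3S,5R)-5-((benzyloxy)methyl)-3-methyldihydrofuran-2(3H)-one (methyl trans to the side chain) | c1ccccc1COC[C@H]1C[C@H](C)C(=O)O1 | intermediate
5 | potassium enolate of 4 | [K]OC1=C(C)C[C@H](COCc2ccccc2)O1 | intermediate (not isolated)
6 | (3S,5R)-5-((benzyloxy)methyl)-3-hydroxy-3-methyldihydrofuran-2(3H)-one (OH trans to the side chain) | c1ccccc1COC[C@H]1C[C@](C)(O)C(=O)O1 | intermediate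
7 | (3S,5R)-5-((benzyloxy)methyl)-3-methyl-3-((triethylsilyl)oxy)dihydrofuran-2(3H)-one | c1ccccc1COC[C@H]1C[C@](C)(O[Si](CC)(CC)CC)C(=O)O1 | intermediate
8 | (3S,5R)-5-(hydroxymethyl)-3-methyl-3-((triethylsilyl)oxy)dihydrofuran-2(3H)-one | OC[C@H]1C[C@](C)(O[Si](CC)(CC)CC)C(=O)O1 | intermediate
9 | (2R,4S)-4-methyl-5-oxo-4-((triethylsilyl)oxy)tetrahydrofuran-2-carbaldehyde | O=C[C@H]1C[C@](C)(O[Si](CC)(CC)CC)C(=O)O1 | intermediate
10 | methyl acrylate | C=CC(=O)OC | starting material
11 | methyl 2-{hydroxy[(2R,4S)-4-methyl-5-oxo-4-((triethylsilyl)oxy)tetrahydrofuran-2-yl]methyl}acrylate (both carbinol epimers) | C=C(C(=O)OC)C(O)[C@H]1C[C@](C)(O[Si](CC)(CC)CC)C(=O)O1 | intermediate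
12 | methyl (Z)-2-(bromomethyl)-3-[(2R,4S)-4-methyl-5-oxo-4-((triethylsilyl)oxy)tetrahydrofuran-2-yl]acrylate | BrC/C(C(=O)OC)=C\[C@H]1C[C@](C)(O[Si](CC)(CC)CC)C(=O)O1 | intermediate
13 | methyl (R)-2,2-dimethyl-1,3-dioxolane-4-carboxylate | COC(=O)[C@H]1COC(C)(C)O1 | starting material
14 | ethynyltrimethylsilane | C#C[Si](C)(C)C | starting material
15 | lithium (trimethylsilyl)acetylide | [Li]C#C[Si](C)(C)C | intermediate (not isolated)
16 | (R)-1-(2,2-dimethyl-1,3-dioxolan-4-yl)-3-(trimethylsilyl)prop-2-yn-1-one | C[Si](C)(C)C#CC(=O)[C@H]1COC(C)(C)O1 | intermediate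
17 | (S)-2,2-dimethyl-4-[4-(trimethylsilyl)but-1-en-3-yn-2-yl]-1,3-dioxolane | C[Si](C)(C)C#CC(=C)[C@H]1COC(C)(C)O1 | intermediate
18 | (S)-3-methylidene-5-(trimethylsilyl)pent-4-yne-1,2-diol | C[Si](C)(C)C#CC(=C)[C@H](O)CO | intermediate
19 | (S)-1,2-bis((tert-butyldimethylsilyl)oxy)-3-methylidene-5-(trimethylsilyl)pent-4-yne | C[Si](C)(C)C#CC(=C)[C@H](O[Si](C)(C)C(C)(C)C)CO[Si](C)(C)C(C)(C)C | intermediate
20 | (S)-2-((tert-butyldimethylsilyl)oxy)-3-methylidene-5-(trimethylsilyl)pent-4-yn-1-ol | C[Si](C)(C)C#CC(=C)[C@H](O[Si](C)(C)C(C)(C)C)CO | intermediate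
21 | (S)-2-((tert-butyldimethylsilyl)oxy)-3-methylidene-5-(trimethylsilyl)pent-4-ynal | C[Si](C)(C)C#CC(=C)[C@H](O[Si](C)(C)C(C)(C)C)C=O | intermediate
22 | methyl (3S,4R,5S)-5-((tert-butyldimethylsilyl)oxy)-4-hydroxy-2,6-dimethylidene-3-[(2R,4S)-4-methyl-5-oxo-4-((triethylsilyl)oxy)tetrahydrofuran-2-yl]-8-(trimethylsilyl)oct-7-ynoate | C=C(C(=O)OC)[C@@H]([C@@H](O)[C@@H](O[Si](C)(C)C(C)(C)C)C(=C)C#C[Si](C)(C)C)[C@H]1C[C@](C)(O[Si](CC)(CC)CC)C(=O)O1 | intermediate (not isolated)
23 | (4R,5R)-5-[(1S)-1-((tert-butyldimethylsilyl)oxy)-2-methylidene-4-(trimethylsilyl)but-3-yn-1-yl]-3-methylidene-4-[(2R,4S)-4-methyl-5-oxo-4-((triethylsilyl)oxy)tetrahydrofuran-2-yl]dihydrofuran-2(3H)-one | C=C1C(=O)O[C@@H]([C@@H](O[Si](C)(C)C(C)(C)C)C(=C)C#C[Si](C)(C)C)[C@H]1[C@H]1C[C@](C)(O[Si](CC)(CC)CC)C(=O)O1 | intermediate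
24 | (4R,5R)-5-[(1S)-1-((tert-butyldimethylsilyl)oxy)-4-iodo-2-methylidenebut-3-yn-1-yl]-3-methylidene-4-[(2R,4S)-4-methyl-5-oxo-4-((triethylsilyl)oxy)tetrahydrofuran-2-yl]dihydrofuran-2(3H)-one | C=C1C(=O)O[C@@H]([C@@H](O[Si](C)(C)C(C)(C)C)C(=C)C#CI)[C@H]1[C@H]1C[C@](C)(O[Si](CC)(CC)CC)C(=O)O1 | intermediate
25 | alkynyllithium from 24 (lithium in place of iodine at C2) | C=C1C(=O)O[C@@H]([C@@H](O[Si](C)(C)C(C)(C)C)C(=C)C#C[Li])[C@H]1[C@H]1C[C@](C)(O[Si](CC)(CC)CC)C(=O)O1 | intermediate (not isolated)
26 | bridged lithium hemiketal: ten-membered ring C1–C10 with O8 bridging C1 and C8 (cis), OLi exo on C1, C2≡C3 alkyne; C5–C8 and C10 configured as in 24 | C=C1C(=O)O[C@@H]2[C@H]1[C@H]3C[C@](C)(O[Si](CC)(CC)CC)[C@](O[Li])(O3)C#CC(=C)[C@@H]2O[Si](C)(C)C(C)(C)C | intermediate (not isolated)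
27 | lithium 8-alkoxide of (5S,6R,7R,8R,10S)-5-((tert-butyldimethylsilyl)oxy)-8-hydroxy-1-oxo-10-((triethylsilyl)oxy)germacra-4(15),11(13)-dien-2-yn-12,6-olide | C=C1C(=O)O[C@@H]2[C@H]1[C@H](O[Li])C[C@](C)(O[Si](CC)(CC)CC)C(=O)C#CC(=C)[C@@H]2O[Si](C)(C)C(C)(C)C | intermediate (not isolated)
28 | (5S,6R,7R,8R,10S)-5-((tert-butyldimethylsilyl)oxy)-8-(isobutyryloxy)-1-oxo-10-((triethylsilyl)oxy)germacra-4(15),11(13)-dien-2-yn-12,6-olide | C=C1C(=O)O[C@@H]2[C@H]1[C@H](OC(=O)C(C)C)C[C@](C)(O[Si](CC)(CC)CC)C(=O)C#CC(=C)[C@@H]2O[Si](C)(C)C(C)(C)C | intermediate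
29 | (5S,6R,7R,8R,10S)-5-((tert-butyldimethylsilyl)oxy)-10-hydroxy-8-(isobutyryloxy)-1-oxogermacra-4(15),11(13)-dien-2-yn-12,6-olide | C=C1C(=O)O[C@@H]2[C@H]1[C@H](OC(=O)C(C)C)C[C@](C)(O)C(=O)C#CC(=C)[C@@H]2O[Si](C)(C)C(C)(C)C | intermediate (not isolated)
30 | (5S,6R,7R,8R,10S)-5-((tert-butyldimethylsilyl)oxy)-8-(isobutyryloxy)-1-oxo-3,10-epoxygermacra-2,4(15),11(13)-trien-12,6-olide | C=C1C(=O)O[C@@H]2[C@H]1[C@H](OC(=O)C(C)C)C[C@]1(C)OC(=CC1=O)C(=C)[C@@H]2O[Si](C)(C)C(C)(C)C | intermediate
31 | (5S,6R,7R,8R,10S)-5-hydroxy-8-(isobutyryloxy)-1-oxo-3,10-epoxygermacra-2,4(15),11(13)-trien-12,6-olide (CNP0384113.2) | C=C1C(=O)O[C@@H]2[C@H]1[C@H](OC(=O)C(C)C)C[C@]1(C)OC(=CC1=O)C(=C)[C@@H]2O | target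

**Step count and risks**

Total: 19 steps. Longest linear sequence: 13 steps (steps 1–8 and 15–19); the aldehyde branch (steps 9–14) has 6 steps.

Steps most likely to fail:

1. Step 17 (Proposed new method). What may go wrong: the alkynyllithium may not reach C1 because the bridged hemiketal is too strained, so that protonation or intermolecular acylation takes over, or the freed C8 alkoxide may translactonise before it is acylated. The fallback closes the same bond at the aldehyde oxidation level by a Nozaki–Hiyama–Kishi macrocyclisation, which is known chemistry for ten-membered cycloalkynols. It sets out from 6. LiAlH4 in THF opens the lactone to the triol F1, and TESOTf with 2,6-lutidine gives the tris(triethylsilyl) ether F2. Hydrogenolysis (H2, Pd/C, EtOAc) gives the primary alcohol F3 and DMP the aldehyde F4. Methyl acrylate with DABCO gives the Morita–Baylis–Hillman adduct F5, and NBS/Me2S the (Z)-allylic bromide F6. Indium in aqueous THF with aldehyde 21 gives the hydroxy ester F7, which PPTS closes to the α-methylene lactone F8 by the stereochemical arguments of step 15. NIS with catalytic AgNO3 gives the iodoalkyne F9, and Swern oxidation turns its primary TES ether directly into the C1 aldehyde F10. CrCl2 with catalytic NiCl2 in THF at high dilution closes C1–C2 to the cyclic propargylic alcohol F11 (either C1 epimer), and DMP gives the ynone F12. PPTS in MeOH at 0 °C should remove the secondary TES ether on O8 ahead of the tertiary one on O10 and the TBS ether, giving the hydroxy ynone F13. Isobutyric anhydride, DMAP and pyridine then give 28, where the fallback returns to the route.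

2. Step 15. What may go wrong: poor facial selectivity if the intrinsic preferences of the aldehyde and the allylindium do not reinforce each other, or erosion of the syn relationship by isomerisation of the allylindium. The fallback replaces the metal Barbier reaction by a catalyst-controlled allylboration. It sets out from 12: bis(pinacolato)diboron with catalytic Pd2(dba)3 gives the allylboronate F14 with the alkene geometry retained. F14 and aldehyde 21 react under a chiral BINOL-derived phosphoric acid (the TRIP enantiomer that delivers the allyl group to the Re face of C6) through a closed boron chair, which fixes syn C6/C7 by geometry and the aldehyde face by the catalyst, to give 22 after work-up. PPTS closes 22 to 23, where the fallback returns to the route.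

3. Step 7. What may go wrong: the slow amine-catalysed addition gives the α-oxygenated aldehyde time to epimerise at the carbon that becomes C8, or to oligomerise. The fallback avoids the amine. It sets out from 9: methyl propiolate is hydroaluminated with iBu2AlH in THF/HMPA at 0 °C to the α-aluminated acrylate F15, which should add to the aldehyde of 9 within minutes at 0 °C and spare the lactone. Aqueous work-up gives 11, where the fallback returns to the route.

Further compounds
F1 | step 17 | (2S,4R)-5-(benzyloxy)-2-methylpentane-1,2,4-triol | c1ccccc1COC[C@H](O)C[C@](C)(O)CO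
F2 | step 17 | (2S,4R)-5-(benzyloxy)-2-methyl-1,2,4-tris((triethylsilyl)oxy)pentane | c1ccccc1COC[C@H](O[Si](CC)(CC)CC)C[C@](C)(O[Si](CC)(CC)CC)CO[Si](CC)(CC)CC
F3 | step 17 | (2R,4S)-4-methyl-2,4,5-tris((triethylsilyl)oxy)pentan-1-ol | OC[C@H](O[Si](CC)(CC)CC)C[C@](C)(O[Si](CC)(CC)CC)CO[Si](CC)(CC)CC
F4 | step 17 | (2R,4S)-4-methyl-2,4,5-tris((triethylsilyl)oxy)pentanal | O=C[C@H](O[Si](CC)(CC)CC)C[C@](C)(O[Si](CC)(CC)CC)CO[Si](CC)(CC)CC
F5 | step 17 | methyl (4R,6S)-3-hydroxy-6-methyl-2-methylidene-4,6,7-tris((triethylsilyl)oxy)heptanoate (both C3 epimers) | C=C(C(=O)OC)C(O)[C@H](O[Si](CC)(CC)CC)C[C@](C)(O[Si](CC)(CC)CC)CO[Si](CC)(CC)CC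
F6 | step 17 | methyl (2Z,4R,6S)-2-(bromomethyl)-6-methyl-4,6,7-tris((triethylsilyl)oxy)hept-2-enoate | BrC/C(C(=O)OC)=C\[C@H](O[Si](CC)(CC)CC)C[C@](C)(O[Si](CC)(CC)CC)CO[Si](CC)(CC)CC
F7 | step 17 | open-chain hydroxy ester, analogue of 22 with the acyclic tris-TES chain C8–C10/C1 in place of the glutamate lactone (C5–C8 and C10 configured as in 22) | C=C(C(=O)OC)[C@@H]([C@@H](O)[C@@H](O[Si](C)(C)C(C)(C)C)C(=C)C#C[Si](C)(C)C)[C@H](O[Si](CC)(CC)CC)C[C@](C)(O[Si](CC)(CC)CC)CO[Si](CC)(CC)CC
F8 | step 17 | α-methylene lactone, analogue of 23 with the acyclic tris-TES chain (C5–C8 and C10 configured as in 23) | C=C1C(=O)O[C@@H]([C@@H](O[Si](C)(C)C(C)(C)C)C(=C)C#C[Si](C)(C)C)[C@H]1[C@H](O[Si](CC)(CC)CC)C[C@](C)(O[Si](CC)(CC)CC)CO[Si](CC)(CC)CC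
F9 | step 17 | iodoalkyne from F8 (iodine in place of the TMS group) | C=C1C(=O)O[C@@H]([C@@H](O[Si](C)(C)C(C)(C)C)C(=C)C#CI)[C@H]1[C@H](O[Si](CC)(CC)CC)C[C@](C)(O[Si](CC)(CC)CC)CO[Si](CC)(CC)CC
F10 | step 17 | C1 aldehyde from F9 (CHO in place of CH2OTES) | C=C1C(=O)O[C@@H]([C@@H](O[Si](C)(C)C(C)(C)C)C(=C)C#CI)[C@H]1[C@H](O[Si](CC)(CC)CC)C[C@](C)(O[Si](CC)(CC)CC)C=O
F11 | step 17 | cyclic propargylic alcohol: 1-hydroxy-5-(TBS-oxy)-8,10-bis(TES-oxy)germacra-4(15),11(13)-dien-2-yn-12,6-olide (C1 epimers; other centres as in 28) | C=C1C(=O)O[C@@H]2[C@H]1[C@H](O[Si](CC)(CC)CC)C[C@](C)(O[Si](CC)(CC)CC)C(O)C#CC(=C)[C@@H]2O[Si](C)(C)C(C)(C)C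
F12 | step 17 | ynone: 1-oxo-5-(TBS-oxy)-8,10-bis(TES-oxy)germacra-4(15),11(13)-dien-2-yn-12,6-olide (centres as in 28) | C=C1C(=O)O[C@@H]2[C@H]1[C@H](O[Si](CC)(CC)CC)C[C@](C)(O[Si](CC)(CC)CC)C(=O)C#CC(=C)[C@@H]2O[Si](C)(C)C(C)(C)C
F13 | step 17 | hydroxy ynone: 8-hydroxy-1-oxo-5-(TBS-oxy)-10-(TES-oxy)germacra-4(15),11(13)-dien-2-yn-12,6-olide (centres as in 28) | C=C1C(=O)O[C@@H]2[C@H]1[C@H](O)C[C@](C)(O[Si](CC)(CC)CC)C(=O)C#CC(=C)[C@@H]2O[Si](C)(C)C(C)(C)C
F14 | step 15 | methyl 3-[(2R,4S)-4-methyl-5-oxo-4-((triethylsilyl)oxy)tetrahydrofuran-2-yl]-2-[(4,4,5,5-tetramethyl-1,3,2-dioxaborolan-2-yl)methyl]acrylate (alkene geometry as in 12) | CC1(C)OB(C/C(C(=O)OC)=C\[C@H]2C[C@](C)(O[Si](CC)(CC)CC)C(=O)O2)OC1(C)C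
F15 | step 7 | diisobutyl[1-(methoxycarbonyl)vinyl]aluminium | C=C(C(=O)OC)[Al](CC(C)C)CC(C)C
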